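## Retrosynthetic overview

1. Target 19, the (3S)-isoflavan, comes from its bis-benzyl ether 18 by global hydrogenolysis in the last step.
2. 18 is cut at the C3–C4 bond to the racemic bis(benzylic) dichloride 17. A nickel/pybox-catalysed enantioconvergent reductive cyclisation closes the pyran ring (the only ring made in the route; rings A and B are bought as arenes) and sets C3 in the same operation.
3. Enabling feature: C3 and C4 are both benzylic (C4 is the CH2 on ring A ortho to O1, C3 is the CH on ring B). Both can therefore be carried as chlorides, the C3 radical is planar and erases the racemic centre, and the O1–C2 ether tether places the two carbons for six-membered ring closure.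
4. 17 comes from keto-aldehyde 15 (double reduction, double deoxychlorination), and 15 from salicylaldehyde 4 (ring A) and α-chloroketone 14 (ring B) by O-alkylation.
5. 4 comes from 2-methoxyresorcinol (formylation, 4-O-benzylation). 14 comes from 2-hydroxy-3,4-dimethoxybenzaldehyde (benzylation, Dakin oxidation, ortho-bromination, O-methylation, Br–Li exchange and acylation with Weinreb amide 11).

Key step: step 11

Remark: isoflavan numbering is used (O1, C2, C3, C4, ring A = C4a–C8a, ring B primed); the target is (3S), and it is assumed that one of the two commercial antipodes of the pybox ligand in step 11 delivers this sense, to be fixed in a calibration run.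

## Route

Step 1
Reactants: 1 2-methoxyresorcinol (2-methoxybenzene-1,3-diol)
Product: 3 2,4-dihydroxy-3-methoxybenzaldehyde, via aryl iminium chloride 2 (not isolated)
Conditions: POCl3, DMF, MeCN, 0 °C → rt; then H2O, 50 °C
Reagents that add atoms: N,N-dimethylformamide CN(C)C=O; water O
Why: Vilsmeier–Haack formylation, in which the chloroiminium electrophile attacks the carbon ortho to one and para to the other hydroxyl of the symmetric resorcinol (C4 and C6 are equivalent, C5 is meta to both), so a single aldehyde should result after hydrolysis of iminium 2.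

Step 2
Reactants: 3 2,4-dihydroxy-3-methoxybenzaldehyde
Product: 4 4-(benzyloxy)-2-hydroxy-3-methoxybenzaldehyde
Conditions: BnBr (1.05 equiv), NaHCO3, MeCN, 80 °C
Reagents that add atoms: benzyl bromide BrCc1ccccc1
Why: Williamson etherification under weak base, selective for the 4-OH because it is para to the formyl group (more acidic) and is not held in the hydrogen bond that ties the 2-OH to the carbonyl oxygen.

Step 3
Reactants: 5 2-hydroxy-3,4-dimethoxybenzaldehyde
Product: 6 2-(benzyloxy)-3,4-dimethoxybenzaldehyde
Conditions: BnBr, K2CO3, DMF, rt
Reagents that add atoms: benzyl bromide BrCc1ccccc1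
Why: Williamson etherification of the only free phenol, which places the benzyl group on the oxygen that becomes O3' of ring B.

Step 4
Reactants: 6 2-(benzyloxy)-3,4-dimethoxybenzaldehyde
Product: 8 2-(benzyloxy)-3,4-dimethoxyphenol, via aryl formate 7 (not isolated)
Conditions: mCPBA, CH2Cl2, 0 °C → rt; then MeOH, K2CO3 (cat.), rt
Reagents that add atoms: 3-chloroperoxybenzoic acid OOC(=O)c1cccc(Cl)c1
Why: Dakin-type Baeyer–Villiger oxidation, in which the electron-rich aryl group (ortho- and para-alkoxy) migrates in the Criegee intermediate to give formate 7, which is methanolysed in the same flask.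

Step 5
Reactants: 8 2-(benzyloxy)-3,4-dimethoxyphenol
Product: 9 2-(benzyloxy)-6-bromo-3,4-dimethoxyphenol
Conditions: NBS, iPr2NH (cat.), CH2Cl2, −78 → 0 °C
Reagents that add atoms: N-bromosuccinimide O=C1CCC(=O)N1Br
Why: amine-catalysed ortho-selective electrophilic bromination of a phenol, where the para position is blocked by OMe and one ortho position by OBn, so bromine should enter the remaining ortho carbon and fix the substitution pattern of ring B.

Step 6
Reactants: 9 2-(benzyloxy)-6-bromo-3,4-dimethoxyphenol
Product: 10 3-(benzyloxy)-1-bromo-2,4,5-trimethoxybenzene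
Conditions: MeI, K2CO3, DMF, rt
Reagents that add atoms: iodomethane CI
Why: Williamson O-methylation of the hindered phenoxide with a small electrophile, which installs the 2'-OMe group.

Step 7
Reactants: 10 3-(benzyloxy)-1-bromo-2,4,5-trimethoxybenzene; 11 2-chloro-N-methoxy-N-methylacetamide
Product: 14 1-[3-(benzyloxy)-2,4,5-trimethoxyphenyl]-2-chloroethan-1-one, via aryllithium 12 (not isolated), via lithium hemiaminal adduct 13 (not isolated)
Conditions: n-BuLi, THF, −78 °C; then 11, −78 → −20 °C; then 1 M HCl
Reagents that add atoms: none
Why: bromine–lithium exchange followed by Weinreb ketone synthesis, in which the chelated tetrahedral adduct 13 does not collapse before the acidic quench, so over-addition is avoided and the α-chloroketone is released directly.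

Step 8
Reactants: 4 4-(benzyloxy)-2-hydroxy-3-methoxybenzaldehyde; 14 1-[3-(benzyloxy)-2,4,5-trimethoxyphenyl]-2-chloroethan-1-one
Product: 15 4-(benzyloxy)-2-{2-[3-(benzyloxy)-2,4,5-trimethoxyphenyl]-2-oxoethoxy}-3-methoxybenzaldehyde
Conditions: K2CO3, DMF, 0 °C → rt
Reagents that add atoms: none
Why: Williamson etherification (SN2 displacement of the activated α-chloroketone by the phenoxide of 4), run cold so that it stays ahead of the Rap–Stoermer aldol cyclisation; it forms the O1–C2 tether.

Step 9
Reactants: 15 keto-aldehyde
Product: 16 rac-1-[3-(benzyloxy)-2,4,5-trimethoxyphenyl]-2-[3-(benzyloxy)-6-(hydroxymethyl)-2-methoxyphenoxy]ethan-1-ol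
Conditions: NaBH4, THF/MeOH, 0 °C; then H2O
Reagents that add atoms: none
Why: borohydride reduction of both carbonyl groups, with the carbinol centre formed as a racemate on purpose because it is erased in step 11.

Step 10
Reactants: 16 racemic diol
Product: 17 rac-1-(benzyloxy)-3-{2-chloro-2-[3-(benzyloxy)-2,4,5-trimethoxyphenyl]ethoxy}-4-(chloromethyl)-2-methoxybenzene
Conditions: 1-chloro-N,N,2-trimethylprop-1-en-1-amine (2.4 equiv), CH2Cl2, 0 °C → rt; evaporation, used at once
Reagents that add atoms: 1-chloro-N,N,2-trimethylprop-1-en-1-amine CC(C)=C(Cl)N(C)C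
Why: deoxychlorination with the Ghosez α-chloroenamine under neutral conditions (no HCl, no base), where both benzylic chlorides should be handleable because O2' and O4' of ring B and O1 of ring A are each flanked by two substituents and twisted out of conjugation and the β-aryloxy group disfavours ionisation at C3, while the amide by-product is an inert co-solvent for step 11.

Step 11
Reactants: 17 racemic dichloride
Product: 18 (3S)-7-(benzyloxy)-3-[3-(benzyloxy)-2,4,5-trimethoxyphenyl]-8-methoxychromane
Conditions: NiBr2·diglyme (10 mol %), iPr-Pybox (13 mol %; the antipode that gives the (3S) product), Mn powder (3 equiv), DMA/THF, 0 °C, 17 added over 8 h (final 0.02 M)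
Reagents that add atoms: none
Why: Proposed new method: intramolecular enantioconvergent nickel-catalysed reductive cross-electrophile coupling of a primary with a racemic secondary benzylic chloride; zerovalent nickel (divalent nickel reduced by Mn) should insert into the unhindered primary C4–Cl bond, the benzylnickel species so formed should, after one-electron reduction, abstract the chlorine atom from C3 of the same molecule, and the planar C3 radical should recombine with nickel to a trivalent dialkylnickel species that reductively eliminates the C3–C4 bond. The closest known reaction types are the nickel/pybox-catalysed enantioconvergent Negishi alkylation of racemic secondary benzylic halides (same radical capture and C(sp3)–C(sp3) reductive elimination at a chiral alkylnickel centre), the nickel/pybox-catalysed reductive alkyl–alkyl coupling of two halides with a metal reductant, and the nickel/bis(oxazoline)-catalysed asymmetric reductive couplings of racemic benzylic chlorides; the ring-closing benzylic–benzylic combination of these is not known. The pyran ring closes through a seven-membered nickelacycle (Ni, C4, C4a, C8a, O1, C2, C3) that contracts to the six-membered ring on reductive elimination, in the net sense a 6-exo-tet substitution at C4. The C3 stereocentre is controlled by the chiral pybox ligand on nickel at the radical capture and reductive elimination stage, and since both enantiomers of 17 give the same radical the racemate should be funnelled into the (3S) product. The step needs ring closure to win over intermolecular homocoupling (secured by the O1–C2 tether and slow addition at high dilution), cross-selectivity (secured by the different activation modes of a primary and a secondary benzylic chloride) and no loss of the aryloxide from C2 (secured by the radical character of C3, which does not fragment the C2–O1 bond, and by Mn, which unlike Zn does not insert directly to give a β-aryloxy organometallic prone to elimination).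

Step 12
Reactants: 18 (3S)-bis-benzyl ether
Product: 19 (3S)-3-(3-hydroxy-2,4,5-trimethoxyphenyl)-8-methoxychroman-7-ol
Conditions: H2 (1 atm), Pd/C (10% w/w), EtOAc/MeOH, rt
Reagents that add atoms: none
Why: hydrogenolysis of the two benzyl aryl ethers over palladium on carbon, which should leave the non-epimerisable C3 centre and the non-benzylic O1–C2 bond untouched.

## Compound list

1 | 2-methoxyresorcinol (2-methoxybenzene-1,3-diol) | COc1c(O)cccc1O | starting material
2 | [(2,4-dihydroxy-3-methoxyphenyl)methylidene]dimethyliminium chloride (formed in the flask) | C[N+](C)=Cc1ccc(O)c(OC)c1O.[Cl-] | intermediate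
3 | 2,4-dihydroxy-3-methoxybenzaldehyde | O=Cc1ccc(O)c(OC)c1O | intermediate
4 | 4-(benzyloxy)-2-hydroxy-3-methoxybenzaldehyde | O=Cc1ccc(OCc2ccccc2)c(OC)c1O | intermediate
5 | 2-hydroxy-3,4-dimethoxybenzaldehyde | O=Cc1ccc(OC)c(OC)c1O | starting material
6 | 2-(benzyloxy)-3,4-dimethoxybenzaldehyde | O=Cc1ccc(OC)c(OC)c1OCc1ccccc1 | intermediate
7 | 2-(benzyloxy)-3,4-dimethoxyphenyl formate (formed in the flask) | O=COc1ccc(OC)c(OC)c1OCc1ccccc1 | intermediate
8 | 2-(benzyloxy)-3,4-dimethoxyphenol | Oc1ccc(OC)c(OC)c1OCc1ccccc1 | intermediate
9 | 2-(benzyloxy)-6-bromo-3,4-dimethoxyphenol | Oc1c(Br)cc(OC)c(OC)c1OCc1ccccc1 | intermediate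
10 | 3-(benzyloxy)-1-bromo-2,4,5-trimethoxybenzene | COc1c(Br)cc(OC)c(OC)c1OCc1ccccc1 | intermediate
11 | 2-chloro-N-methoxy-N-methylacetamide | CON(C)C(=O)CCl | starting material
12 | [3-(benzyloxy)-2,4,5-trimethoxyphenyl]lithium (formed in the flask) | [Li]c1cc(OC)c(OC)c(OCc2ccccc2)c1OC | intermediate
13 | lithium 1-[3-(benzyloxy)-2,4,5-trimethoxyphenyl]-2-chloro-1-[methoxy(methyl)amino]ethan-1-olate (formed in the flask) | [Li]OC(CCl)(N(C)OC)c1cc(OC)c(OC)c(OCc2ccccc2)c1OC | intermediate
14 | 1-[3-(benzyloxy)-2,4,5-trimethoxyphenyl]-2-chloroethan-1-one | O=C(CCl)c1cc(OC)c(OC)c(OCc2ccccc2)c1OC | intermediate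
15 | 4-(benzyloxy)-2-{2-[3-(benzyloxy)-2,4,5-trimethoxyphenyl]-2-oxoethoxy}-3-methoxybenzaldehyde | O=Cc1ccc(OCc2ccccc2)c(OC)c1OCC(=O)c1cc(OC)c(OC)c(OCc2ccccc2)c1OC | intermediate
16 | rac-1-[3-(benzyloxy)-2,4,5-trimethoxyphenyl]-2-[3-(benzyloxy)-6-(hydroxymethyl)-2-methoxyphenoxy]ethan-1-ol | OCc1ccc(OCc2ccccc2)c(OC)c1OCC(O)c1cc(OC)c(OC)c(OCc2ccccc2)c1OC | intermediate
17 | rac-1-(benzyloxy)-3-{2-chloro-2-[3-(benzyloxy)-2,4,5-trimethoxyphenyl]ethoxy}-4-(chloromethyl)-2-methoxybenzene | ClCc1ccc(OCc2ccccc2)c(OC)c1OCC(Cl)c1cc(OC)c(OC)c(OCc2ccccc2)c1OC | intermediate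
18 | (3S)-7-(benzyloxy)-3-[3-(benzyloxy)-2,4,5-trimethoxyphenyl]-8-methoxychromane | COc1cc([C@H]2COc3c(ccc(OCc4ccccc4)c3OC)C2)c(OC)c(OCc2ccccc2)c1OC | intermediate
19 | (3S)-3-(3-hydroxy-2,4,5-trimethoxyphenyl)-8-methoxychroman-7-ol | COc1cc([C@H]2COc3c(ccc(O)c3OC)C2)c(OC)c(O)c1OC | target

## Step count and risks

Total step count: 12 steps. Longest linear sequence: 10 steps (5 → 19 through steps 3–12); the ring A branch (steps 1–2) joins at step 8.

Steps most likely to fail:

1. Step 11 (Proposed new method). What may go wrong: intermolecular homocoupling or oligomerisation instead of ring closure, hydrodechlorination, loss of the aryloxide from C2 by β-elimination at a C3–metal species, or low enantioselectivity. The fallback uses known chemistry and sets out from keto-aldehyde 15. Intramolecular McMurry coupling (TiCl4, Zn, pyridine, THF, reflux, slow addition) should join the two carbonyl carbons to give 7-(benzyloxy)-3-[3-(benzyloxy)-2,4,5-trimethoxyphenyl]-8-methoxy-2H-chromene F1. Iridium-catalysed asymmetric hydrogenation of the trisubstituted C3=C4 double bond ([Ir(cod)((R)-tBu-PHOX)]BArF or its antipode, H2 50 bar, CH2Cl2), a reaction type established for 3-aryl-2H-chromenes, should then give 18, where the route is rejoined.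

2. Step 10. What may go wrong: ionisation of the secondary benzylic chloride during its formation or handling, followed by loss of HCl to the aryl styryl ether or capture of the cation by ring A. The fallback sets out from 15 and avoids benzylic halides altogether. Double Wittig methylenation (Ph3PCH3Br, KOtBu, THF) should give 1-(benzyloxy)-3-({2-[3-(benzyloxy)-2,4,5-trimethoxyphenyl]prop-2-en-1-yl}oxy)-4-ethenyl-2-methoxybenzene F2. Ring-closing metathesis (second-generation Grubbs catalyst RuCl2(=CHPh)(H2IMes)(PCy3), toluene, 80 °C) should then form the C3=C4 bond of the 2H-chromene F1 described above, and the same iridium-catalysed asymmetric hydrogenation returns to the route at 18.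

3. Step 8. What may go wrong: base-mediated intramolecular aldol condensation of the new phenacyl ether onto the ortho-formyl group (Rap–Stoermer cyclisation to a 2-aroylbenzofuran) in competition with simple O-alkylation. The fallback sets out from 4 and removes the aldehyde before the alkylation. NaBH4 reduction should give 3-(benzyloxy)-6-(hydroxymethyl)-2-methoxyphenol F3. Chemoselective O-alkylation of its phenol with 14 (K2CO3, DMF, rt) should give 1-[3-(benzyloxy)-2,4,5-trimethoxyphenyl]-2-[3-(benzyloxy)-6-(hydroxymethyl)-2-methoxyphenoxy]ethan-1-one F4, and NaBH4 reduction of the ketone returns to the route at diol 16.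

## Further compounds

F1 | step 11 | 7-(benzyloxy)-3-[3-(benzyloxy)-2,4,5-trimethoxyphenyl]-8-methoxy-2H-chromene | COc1cc(C2=Cc3ccc(OCc4ccccc4)c(OC)c3OC2)c(OC)c(OCc2ccccc2)c1OC
F2 | step 10 | 1-(benzyloxy)-3-({2-[3-(benzyloxy)-2,4,5-trimethoxyphenyl]prop-2-en-1-yl}oxy)-4-ethenyl-2-methoxybenzene | C=Cc1ccc(OCc2ccccc2)c(OC)c1OCC(=C)c1cc(OC)c(OC)c(OCc2ccccc2)c1OC
F3 | step 8 | 3-(benzyloxy)-6-(hydroxymethyl)-2-methoxyphenol | OCc1ccc(OCc2ccccc2)c(OC)c1O
F4 | step 8 | 1-[3-(benzyloxy)-2,4,5-trimethoxyphenyl]-2-[3-(benzyloxy)-6-(hydroxymethyl)-2-methoxyphenoxy]ethan-1-one | OCc1ccc(OCc2ccccc2)c(OC)c1OCC(=O)c1cc(OC)c(OC)c(OCc2ccccc2)c1OC
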